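The vessel is closed, stirred and isothermal, and it holds two solids, neither in solution at the start; beta is this flask, followed so far.

| setting | beta | theta | flask |
|---|---|---|---|
| solid substrate | 10 mM | 10 mM | 10 mM |
| solid reagent | 0.90 equiv | 1.4 equiv | 0.900 equiv |
| remark | the very flask that is asked about, followed so far | run made earlier |  |
| time |  |  | 40 h |

| run | time / h | product / % |
|---|---|---|
| beta | 4.00 | 68 |
| beta | 8.00 | 79 |
| beta | 12.0 | 87 |
| beta | 15.0 | 90 |
| theta | 3.00 | 82 |
| theta | 8.00 | 99 |
| theta | 15.0 | 99 |
| theta | 40.0 | 100 |

(readings scatter by 2 percentage points)

* why nothing more happens at 40 h, or that something still does (for what has run out or reacted, a solid counts together with what of it has only dissolved) (all of the solid substrate has reacted / the partner has run out first / it is still moving)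
* amount of product at 40 h, in percent of the solid substrate charged

- solid substrate, solid reagent is a solid; its amount is given per volume of the solution
- at the start none of the solid substrate is in solution
- at the start none of the solid reagent is in solution
- what has only dissolved of solid substrate counts as not reacted
- the reaction counts as stopped when no species that holds the solid substrate changes by six tenths of a point or more over the second half of the time

*What bounds beta's product?* Counting does, if one solid reagent serves one solid substrate. Equivalents times charge gives 9.00 mM: this is the reagent ceiling, the [product] that the solid reagent can pay for, one for one.

*Why one for one?* Beta's last reading is 90%, which reads as 9.00 mM of product from a charge worth 9.00 mM. Within the scatter of 2 percentage points, that reading does not ask for more than one reagent per product.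

*And less than one?* That is the weak spot. Theta's ceiling of 14.0 mM stands above its 10 mM of substrate, and theta reached 100%, so theta cannot tell. Beta's readings end at 15.0 h, still 3 points up on the reading before, so they leave this open too.

*Your answer?* I commit to 90.0% at 40 h, with solid reagent as the limiting reagent and 1.00 mM of substrate unreacted.

The forecast says the same: the partner has run out first, at 90%, its range skewed slightly upward. It notes: “Theta shows the substrate can go fully to product when the reagent is in excess”.

In the asked flask the partner has run out first, with 0.022% of its charge left, and product stands at 90.0% at 40 h, which is 9.00 mM against the ceiling of 9.00 mM.

solid substrate ⇌ dissolved substrate, rate k1*(cs1 - [dissolved substrate]) while solid is left; crystals form when [dissolved substrate] > cs1 (solubility = 3.30 mM, k = 0.0390 min⁻¹); dissolved substrate + partner → product (k = 2.70 L mol⁻¹ min⁻¹); solid reagent ⇌ partner, rate k3*(cs3 - [partner]) while solid is left; crystals form when [partner] > cs3 (solubility = 9.90 mM, k = 0.660 min⁻¹) A neighbouring flask, with 0.230 equiv of solid reagent, has a ceiling of 2.30 mM and gives 23.0%, or 2.30 mM, with 44.0% still solid substrate. The asked flask is at rest: at 400 h product stands at 90.0% and dissolved substrate at 10.0%. The partner left in the asked flask at 40.0 h, 0.00199 mM, is worth 0.0199% of the solid substrate charged as product.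

All runs are simulated from invented constants, noise included.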